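The route disconnects the CH2–CH2 bridge between ring C (the 4-hydroxy-3-aryloxyphenyl ring) and ring D (the catechol ring). On ring D the hydroxyl oxygen on C2 sits ortho to C1, which bears the bridge, so this oxygen, C2, C1 and the two bridge carbons are treated as the furan ring of a 7-methoxy-2-arylbenzofuran. The key step acylates an ortho-hydroxybenzylphosphonium salt with the ring C aroyl chloride and lets the ylide olefinate the new ester carbonyl, which forms the bridge C=C bond and closes the furan in one operation. Its precursors are (2-hydroxy-3-methoxybenzyl)triphenylphosphonium bromide and a methyl-protected acid chloride that already contains rings A, B and C.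

Key step: step 8

Remark: the target has no stereocenter. Ring A is the 3-hydroxyphenyl ring, ring B the para-phenylene ring, ring C the 4-hydroxy-3-aryloxyphenyl ring and ring D the 2,3-dihydroxyphenyl ring (C1 bears the bridge, C2 and C3 the hydroxyls). The only stereocenter met on the route, C2 of a dihydrobenzofuran passed through during ring opening, forms as a racemate and is removed in the same flask.

Step 1
Reactants: 1 o-vanillin (2-hydroxy-3-methoxybenzaldehyde)
Product: 2 2-hydroxy-3-methoxybenzyl alcohol
Conditions: NaBH4, MeOH, 0 °C to rt; aq NH4Cl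
Reagents that add atoms: none
Why: Borohydride reduction of an aryl aldehyde to the benzylic alcohol, to which the phenol and the methyl ether are inert.

Step 2
Reactants: 2 2-hydroxy-3-methoxybenzyl alcohol
Product: 3 (2-hydroxy-3-methoxybenzyl)triphenylphosphonium bromide
Conditions: PPh3·HBr, MeCN, reflux
Reagents that add atoms: triphenylphosphine hydrobromide, [PH+](c1ccccc1)(c1ccccc1)c1ccccc1.[Br-]
Why: Acid-promoted loss of water from the ortho-hydroxybenzyl alcohol gives an ortho-quinone methide or benzylic cation that PPh3 captures (SN1-type phosphonium salt formation), and the salt should crystallise from MeCN.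

Step 3
Reactants: 4 methyl 3-hydroxy-4-methoxybenzoate; 5 4-fluorobenzaldehyde
Product: 6 methyl 3-(4-formylphenoxy)-4-methoxybenzoate
Conditions: K2CO3, DMF, 120 °C
Reagents that add atoms: none
Why: Nucleophilic aromatic substitution (addition–elimination) of the phenoxide of 4 at the fluoride para to the activating formyl group, under a carbonate base that leaves the methyl ester intact in dry DMF.

Step 4
Reactants: 6 methyl 3-(4-formylphenoxy)-4-methoxybenzoate; 7 diethyl (3-methoxybenzyl)phosphonate
Product: 8 methyl 4-methoxy-3-{4-[(E)-2-(3-methoxyphenyl)ethenyl]phenoxy}benzoate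
Conditions: NaOMe, DMF, 0 °C to rt
Reagents that add atoms: none
Why: Horner–Wadsworth–Emmons olefination of the aryl aldehyde by the benzylphosphonate anion should give the (E)-stilbene, whose geometry is of no consequence because the alkene is hydrogenated next, and methoxide cannot scramble the methyl ester.

Step 5
Reactants: 8 methyl 4-methoxy-3-{4-[(E)-2-(3-methoxyphenyl)ethenyl]phenoxy}benzoate
Product: 9 methyl 4-methoxy-3-{4-[2-(3-methoxyphenyl)ethyl]phenoxy}benzoate
Conditions: H2 (1 atm), 10% Pd/C, EtOAc, rt
Reagents that add atoms: none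
Why: Heterogeneous catalytic hydrogenation of the stilbene C=C bond, under which the ester, the aryl methyl ethers and the diaryl ether are unchanged.

Step 6
Reactants: 9 methyl 4-methoxy-3-{4-[2-(3-methoxyphenyl)ethyl]phenoxy}benzoate
Product: 10 4-methoxy-3-{4-[2-(3-methoxyphenyl)ethyl]phenoxy}benzoic acid
Conditions: LiOH·H2O, THF/MeOH/H2O, 50 °C; then 1 M HCl
Reagents that add atoms: lithium hydroxide, [Li+].[OH-]
Why: Saponification of the methyl ester (acyl–oxygen cleavage by hydroxide) followed by acidification, with all ethers inert.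

Step 7
Reactants: 10 4-methoxy-3-{4-[2-(3-methoxyphenyl)ethyl]phenoxy}benzoic acid
Product: 11 4-methoxy-3-{4-[2-(3-methoxyphenyl)ethyl]phenoxy}benzoyl chloride
Conditions: (COCl)2, DMF (cat.), CH2Cl2, 0 °C to rt; evaporate, crude used
Reagents that add atoms: oxalyl chloride, O=C(Cl)C(=O)Cl
Why: Acid chloride formation through the chloroiminium (Vilsmeier-type) catalyst from DMF and oxalyl chloride, with only gaseous by-products so that the crude chloride can be used after evaporation.

Step 8
Reactants: 3 (2-hydroxy-3-methoxybenzyl)triphenylphosphonium bromide; 11 4-methoxy-3-{4-[2-(3-methoxyphenyl)ethyl]phenoxy}benzoyl chloride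
Product: 14 7-methoxy-2-(4-methoxy-3-{4-[2-(3-methoxyphenyl)ethyl]phenoxy}phenyl)-1-benzofuran, via O-aroyl phosphonium bromide 12 (not isolated), via ester ylide 13 (not isolated)
Conditions: Et3N (3.5 equiv), toluene, rt then reflux
Reagents that add atoms: none
Why: Et3N first drives O-acylation of the phenol of 3 by 11 to ester 12 and then deprotonates the benzylic CH2–P group to ylide 13, whose carbanion adds to the adjacent ester carbonyl; the oxaphosphetane collapses to the benzofuran C2=C3 bond and Ph3P=O (intramolecular Wittig reaction). The closest known reaction type is this same intramolecular Wittig synthesis of 2-arylbenzofurans from ortho-hydroxybenzylphosphonium salts and aroyl chlorides, which accepts electron-rich aroyl partners and a methoxy group next to the phenol. The furan ring closes in a 5-exo-trig mode, the ylide carbon attacking the ester C=O whose oxygen lies outside the new ring and leaves with phosphorus. No stereocenter is created. The step needs O-acylation before any ylide chemistry and no second acylation at the ylide carbon; the phenol is the only acidic and nucleophilic site of 3 under Et3N at room temperature, and slow addition of close to one equivalent of 11 should keep the 3-aroylbenzofuran by-product down. Regiochemistry is fixed by the ortho relation of OH and CH2P in 3, so the former phenol oxygen becomes O1 next to the methoxy-bearing C7 and the carbonyl carbon of 11 becomes C2.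

Step 9
Reactants: 14 7-methoxy-2-(4-methoxy-3-{4-[2-(3-methoxyphenyl)ethyl]phenoxy}phenyl)-1-benzofuran
Product: 16 2-methoxy-6-[2-(4-methoxy-3-{4-[2-(3-methoxyphenyl)ethyl]phenoxy}phenyl)ethyl]phenol, via racemic dihydrobenzofuran 15 (not isolated)
Conditions: H2 (5 bar), 10% Pd/C, AcOH, 60 °C
Reagents that add atoms: none
Why: Catalytic hydrogenation of the furan C2=C3 bond gives racemic 15 (its C2 stereocenter is set without control and removed at once), whose C2–O bond is a benzylic aryl ether activated by the para-methoxyphenyl ring C and should undergo hydrogenolysis in acetic acid, as in the known Pd-catalysed opening of 2-aryl-2,3-dihydrobenzofurans, while the diaryl ether and the aryl methyl ethers have no benzylic C–O bond and stay.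

Step 10
Reactants: 16 2-methoxy-6-[2-(4-methoxy-3-{4-[2-(3-methoxyphenyl)ethyl]phenoxy}phenyl)ethyl]phenol
Product: 17 3-[2-(4-hydroxy-3-{4-[2-(3-hydroxyphenyl)ethyl]phenoxy}phenyl)ethyl]benzene-1,2-diol
Conditions: BBr3, CH2Cl2, −78 °C to rt; then H2O
Reagents that add atoms: none
Why: Lewis acid demethylation of aryl methyl ethers (boron coordination to oxygen, then bromide SN2 attack at methyl) should remove all three methyl groups, while the diaryl ether offers no alkyl carbon to bromide and survives.

Compound list
1 | o-vanillin (2-hydroxy-3-methoxybenzaldehyde) | COc1cccc(C=O)c1O | starting material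
2 | 2-hydroxy-3-methoxybenzyl alcohol | COc1cccc(CO)c1O | intermediate
3 | (2-hydroxy-3-methoxybenzyl)triphenylphosphonium bromide | COc1cccc(C[P+](c2ccccc2)(c2ccccc2)c2ccccc2)c1O.[Br-] | intermediate
4 | methyl 3-hydroxy-4-methoxybenzoate | COC(=O)c1ccc(OC)c(O)c1 | starting material
5 | 4-fluorobenzaldehyde | O=Cc1ccc(F)cc1 | starting material
6 | methyl 3-(4-formylphenoxy)-4-methoxybenzoate | COC(=O)c1ccc(OC)c(Oc2ccc(C=O)cc2)c1 | intermediate
7 | diethyl (3-methoxybenzyl)phosphonate | CCOP(=O)(Cc1cccc(OC)c1)OCC | starting material
8 | methyl 4-methoxy-3-{4-[(E)-2-(3-methoxyphenyl)ethenyl]phenoxy}benzoate | COC(=O)c1ccc(OC)c(Oc2ccc(/C=C/c3cccc(OC)c3)cc2)c1 | intermediate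
9 | methyl 4-methoxy-3-{4-[2-(3-methoxyphenyl)ethyl]phenoxy}benzoate | COC(=O)c1ccc(OC)c(Oc2ccc(CCc3cccc(OC)c3)cc2)c1 | intermediate
10 | 4-methoxy-3-{4-[2-(3-methoxyphenyl)ethyl]phenoxy}benzoic acid | OC(=O)c1ccc(OC)c(Oc2ccc(CCc3cccc(OC)c3)cc2)c1 | intermediate
11 | 4-methoxy-3-{4-[2-(3-methoxyphenyl)ethyl]phenoxy}benzoyl chloride | COc1ccc(C(=O)Cl)cc1Oc1ccc(CCc2cccc(OC)c2)cc1 | intermediate
12 | {3-methoxy-2-[(4-methoxy-3-{4-[2-(3-methoxyphenyl)ethyl]phenoxy}benzoyl)oxy]benzyl}triphenylphosphonium bromide | COc1cccc(C[P+](c2ccccc2)(c2ccccc2)c2ccccc2)c1OC(=O)c1ccc(OC)c(Oc2ccc(CCc3cccc(OC)c3)cc2)c1.[Br-] | intermediate (not isolated)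
13 | 2-methoxy-6-[(triphenylphosphoranylidene)methyl]phenyl 4-methoxy-3-{4-[2-(3-methoxyphenyl)ethyl]phenoxy}benzoate | COc1cccc(C=P(c2ccccc2)(c2ccccc2)c2ccccc2)c1OC(=O)c1ccc(OC)c(Oc2ccc(CCc3cccc(OC)c3)cc2)c1 | intermediate (not isolated)
14 | 7-methoxy-2-(4-methoxy-3-{4-[2-(3-methoxyphenyl)ethyl]phenoxy}phenyl)-1-benzofuran | COc1cccc2cc(-c3ccc(OC)c(Oc4ccc(CCc5cccc(OC)c5)cc4)c3)oc12 | intermediate
15 | racemic 7-methoxy-2-(4-methoxy-3-{4-[2-(3-methoxyphenyl)ethyl]phenoxy}phenyl)-2,3-dihydro-1-benzofuran | COc1cccc2c1OC(c1ccc(OC)c(Oc3ccc(CCc4cccc(OC)c4)cc3)c1)C2 | intermediate (not isolated)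
16 | 2-methoxy-6-[2-(4-methoxy-3-{4-[2-(3-methoxyphenyl)ethyl]phenoxy}phenyl)ethyl]phenol | COc1cccc(CCc2ccc(OC)c(Oc3ccc(CCc4cccc(OC)c4)cc3)c2)c1O | intermediate
17 | 3-[2-(4-hydroxy-3-{4-[2-(3-hydroxyphenyl)ethyl]phenoxy}phenyl)ethyl]benzene-1,2-diol | Oc1cccc(CCc2ccc(Oc3cc(CCc4cccc(O)c4O)ccc3O)cc2)c1 | target

Total step count: 10. Longest linear sequence: 8 (steps 3 to 10, from 4 and 5 to 17). Alcohol 2 is also a catalogue compound; buying it would remove step 1.

Steps most likely to fail

Step 8. The ylide may be acylated a second time at carbon, or ring closure onto the electron-rich (para-methoxy) ester carbonyl may be slow enough for ester cleavage by adventitious water to compete. The fallback forms the bridge by an intermolecular Wittig reaction. It sets out from acid chloride 11, which LiAlH(OtBu)3 in THF at −78 °C should reduce to 4-methoxy-3-{4-[2-(3-methoxyphenyl)ethyl]phenoxy}benzaldehyde F1. Salt 3 with KOtBu (2.2 equiv, THF, 0 °C) gives the phenoxide ylide, which olefinates F1 to 2-methoxy-6-[2-(4-methoxy-3-{4-[2-(3-methoxyphenyl)ethyl]phenoxy}phenyl)ethenyl]phenol F2 (E/Z mixture). Hydrogenation (H2, 10% Pd/C, EtOAc) then saturates the alkene, and the route is rejoined at phenol 16, bypassing 14.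

Step 9. The aromatic furan may resist hydrogenation, or reduction may stall at dihydrobenzofuran 15 because hydrogenolysis is slow, while more forcing conditions start to saturate arene rings. The fallback replaces surface catalysis by ionic hydrogenation, from benzofuran 14 with Et3SiH in CF3CO2H/CH2Cl2. Protonation at C3 gives a C2 cation stabilised by O1 and the para-methoxyphenyl ring, and hydride transfer gives 15. The acid then ionises the benzylic C2–O bond (a para-methoxybenzyl aryl ether) and a second hydride transfer gives 16, where the route is rejoined. No new compound is made.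

Step 10. Ether cleavage may stop short of all three methyl groups, or the free catechol may degrade oxidatively during the Lewis acid treatment and aqueous quench. The fallback reverses the order of the last two operations, setting out from benzofuran 14. BBr3 in CH2Cl2 should give 2-(4-hydroxy-3-{4-[2-(3-hydroxyphenyl)ethyl]phenoxy}phenyl)-1-benzofuran-7-ol F3, a triol without a catechol. Hydrogenation and hydrogenolysis (H2, 10% Pd/C, AcOH) then pass through racemic 2-(4-hydroxy-3-{4-[2-(3-hydroxyphenyl)ethyl]phenoxy}phenyl)-2,3-dihydro-1-benzofuran-7-ol F4 (not isolated), helped by the free para-hydroxyl of ring C. The catechol is thus revealed under hydrogen in the last operation, and the route comes back at target 17.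

Further compounds
F1 | step 8 | 4-methoxy-3-{4-[2-(3-methoxyphenyl)ethyl]phenoxy}benzaldehyde | COc1ccc(C=O)cc1Oc1ccc(CCc2cccc(OC)c2)cc1
F2 | step 8 | 2-methoxy-6-[2-(4-methoxy-3-{4-[2-(3-methoxyphenyl)ethyl]phenoxy}phenyl)ethenyl]phenol (E/Z mixture, E isomer drawn) | COc1cccc(/C=C/c2ccc(OC)c(Oc3ccc(CCc4cccc(OC)c4)cc3)c2)c1O
F0 | step 9 | none | none
F3 | step 10 | 2-(4-hydroxy-3-{4-[2-(3-hydroxyphenyl)ethyl]phenoxy}phenyl)-1-benzofuran-7-ol | Oc1cccc2cc(-c3ccc(O)c(Oc4ccc(CCc5cccc(O)c5)cc4)c3)oc12
F4 | step 10 | racemic 2-(4-hydroxy-3-{4-[2-(3-hydroxyphenyl)ethyl]phenoxy}phenyl)-2,3-dihydro-1-benzofuran-7-ol | Oc1cccc2c1OC(c1ccc(O)c(Oc3ccc(CCc4cccc(O)c4)cc3)c1)C2
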